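## Structural features

The target (26) has one ring, a cyclohexene C1–C6. Its sp2 carbon C1 carries a C7≡C8 alkyne conjugated to a 1,1-disubstituted alkene at C9 (exocyclic =CH2). C10 is a doubly allylic methylene leading to an E C11=C12 alkene and the tertiary carbinol C13 with two methyl groups. The rest of the ring holds four contiguous oxygenated stereocentres: C3 (OAc), C4 (OMe), C5 (OH) and C6 (OH). They are 3,4-cis, 4,5-trans and 5,6-cis, with absolute configuration 3S,4R,5S,6S in this numbering. The fragile groups are the allylic acetate (ionisable by zerovalent palladium, labile to base), the tertiary allylic alcohol (ionised by acid), the skipped diene (isomerisation at C10) and the enyne (reduction, hydrometalation). The real difficulty is to place three different oxygen functions (acetate, methyl ether, free cis-diol) on four neighbouring carbons of one enantiomer, and to attach an alkyne to a fully substituted alkene carbon next to a carbinol. The key step uses two facts. C1 is the α-carbon of a C7 acyl group and also the neighbour of carbinol C6, which is the 2-(hydroxyalkyl)acrylate pattern of a Morita–Baylis–Hillman adduct. C3, C4 and C5 with their oxygens coincide with C4, C3 and C2 of L-arabinose, whose O3 becomes the methyl ether. C7 arrives at the carboxyl oxidation level and is converted to the alkyne afterwards.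

## Logic of the disconnections

26 ⇒ 23 (through 25 and 24). The acyl–O3 bond is cut first because the acetate is the most fragile group and would not survive hydride, amide base or fluoride. The gain is a precursor without protecting groups. The demand is that acetylation finds O3 among four hydroxyls; the cis-5,6-diol is therefore masked in the flask as a cyclic boronate and released under neutral conditions.

23 ⇒ 22. Three Si–O bonds (O3, O5, O6) are cut. Identical silyl ethers keep the earlier steps simple, and fluoride removes them without acid, which the C13 carbinol requires.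

22 ⇒ 16 + 21. The C8–C9 bond between the sp and sp2 carbons is cut. This separates the chiral ring from the achiral side chain at the only bond that a Pd(PPh3)4/CuI coupling makes directly. The forward step must tolerate a free tertiary alcohol and must not isomerise the skipped diene.

21 ⇒ 17 + 18 (through 20 and 19). The C10–C11 bond is cut so that the E alkene comes from syn-hydrometalation of a terminal alkyne and the bromoalkene comes from a symmetrical allyl electrophile. The forward step needs an alkenyl metal that attacks the allylic and not the vinylic C–Br bond.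

16 ⇒ 15 ⇒ 14 ⇒ 13 ⇒ 12. C8 is removed (one-carbon homologation of an aldehyde), C7 is taken back through alcohol to ester, and the O6 silyl group is removed. The gain is that C7 is traced to an ester on C1. The demand is a homologation that works on a conjugated, hindered aldehyde.

12 ⇒ 11. The C1–C6 bond is cut, which opens the ring to an acyclic enoate aldehyde. This removes the ring and one stereocentre in one operation and leaves a chain whose three stereocentres are those of a pentose. The forward step must close the six-membered ring faster than intermolecular reactions and must set C6 cis to the C5 oxygen.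

11 ⇒ 10 ⇒ 7 + 8 (through 9). The C6 aldehyde is masked as a dithioacetal and the C1=C2 alkene is cut (Wittig). The mask allows the sugar C1 to wait while the sugar C5 is oxidised and extended. The forward unmasking must spare silyl ethers, the enoate and the configuration at C5.

7 ⇒ 6 ⇒ 5. Si–O bonds are cut. All three hydroxyls are silylated and the primary one is released again, so the sugar C5 is the only carbinol open to oxidation.

5 ⇒ 4 ⇒ 2 (through 3) ⇒ 1. The two C–S bonds, the O3–CH3 bond and the glycosidic bond are cut. The pyranoside holds O3 and O4 as a cis-diol, so O3 can be methylated selectively through tin; mercaptolysis then turns the ring into the open chain. The demand is regiocontrol in the single methylation.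

## Other disconnections considered

Alternative 1: The ring is taken from an aromatic precursor, the achiral quinone monoketal A1. The cut is the pair of C–O bonds (C4–O and C5–O) of an oxirane. The forward key step would be a nucleophilic (Weitz–Scheffer) epoxidation of one of the two homotopic enone alkenes of A1 with an alkyl hydroperoxide and a chiral cinchona-derived quaternary ammonium phase-transfer catalyst, giving the epoxy enone A2. Later steps would be iodination at C1 and alkyne coupling, reduction of the C6 ketone, methanolysis of the oxirane at C4 with inversion, unmasking and reduction at C3, and acetylation.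
- In its favour: the ring is bought and not built, the key step is catalytic and sets C4 and C5 together, and the route is probably the shortest of the four. It also follows the likely biogenesis of the methyl ether from an epoxide. On step economy it is the better plan.
- Against it: the absolute configuration rests on catalyst control in a desymmetrisation that is unlikely to be complete for an unsubstituted monoketal. C3 and C6 must each be set by a separate ketone reduction. The oxirane must open at C4 and not at C5, on conformational grounds only. The two carbinols at C3 and C6 must then be told apart for monoacetylation.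
- Comparison: in the chosen plan three of the four stereocentres come from the pentose and the methyl ether is in place from the second step, which is the stronger position on structure. Mechanistically both plans turn on a conjugate addition to an electron-poor alkene. The two are equal in how the side chain is joined, by alkyne cross-coupling at C1.

Alternative 2: The C2–C3 bond is cut (retro-aldol) and the ring is traced to the hex-5-enopyranoside A4, made from D-galactose A3. In the forward step catalytic Hg(OCOCF3)2 in aqueous acetone would oxymercurate the exocyclic enol ether, the hemiacetal would open to a keto aldehyde, and intramolecular aldol reaction would give the cyclohexanone A5.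
- In its favour: A5 would hold all four stereocentres. C4, C5 and C6 come from the sugar, and C3 from an aldol whose usual preference (new hydroxyl cis to the sugar O2 substituent) is the one required. Methylation of O2 next to a 3,4-acetonide is regiochemically trivial, which is better than the tin-mediated methylation used here. The C3 hydroxyl arrives already differentiated from the 5,6-diol, which is also better than the late differentiation of the chosen plan.
- Against it: C1 is a ketone and C7 is absent, so the alkyne must be added to the ring and the C1=C2 alkene made regioselectively. A5 is a β-hydroxy ketone prone to E1cB loss of the C3 oxygen, which would place the alkene at C2=C3 and destroy C3. The route uses a mercury salt. The acetonide must finally be removed with acid in the presence of the C13 carbinol and the allylic acetate.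
- Comparison: on stereochemistry the alternative is the equal of the chosen plan. On mechanism both are six-membered aldol-type closures of sugar-derived dicarbonyl compounds, but the chosen closure returns the C1=C2 alkene and the C7 carbon in the same step. The step count is expected to be similar or slightly higher for the alternative.

Alternative 3: The C3–C4 bond is cut (retro-pinacol) to the Z-enynal dialdehyde A6. In the forward step SmI2 would reduce the two aldehydes to ketyls and couple them through a samarium-bridged diolate, giving the cis-diol A7 with both new hydroxyls trans to the C5 oxygen.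
- In its favour: the alkyne and the C1=C2 alkene are in place before ring closure, so fewer steps follow it; on that count the alternative is better. Two stereocentres are set at once with the required 3,4-cis relationship.
- Against it: A7 has free, undifferentiated hydroxyls at C3 and C4. The non-allylic, more hindered C4 hydroxyl would have to be methylated selectively, a problem the chosen plan never meets. A6 needs a geometrically pure trisubstituted Z-enal that can isomerise, and its α-alkoxy aldehyde can epimerise. The ketyl of a conjugated enynal is delocalised and may couple or be reduced elsewhere. The acetonide again has to be removed with acid at the end.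
- Comparison: both plans close the ring between two carbonyl-derived carbons under substrate control by the neighbouring oxygen, and are equal in that respect. The chosen closure is indifferent to alkene geometry, whereas the alternative depends on it. Overall length is expected to be comparable.

Key step: step 8

Remark on the chemistry: carbocycles and their open-chain precursors are described in the numbering of the target (C1 to C13 as above) and sugar derivatives in carbohydrate numbering; 2 and 17 are also articles of commerce, 17 is taken as purchased, and buying 2 would save step 1.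

## Steps

Step 1
Reactants: 1 L-arabinose
Product: 2 methyl β-L-arabinopyranoside
Conditions: HCl (1% in MeOH), reflux; crystallisation
Reagents that add atoms: methanol, CO
Why: Fischer glycosidation under thermodynamic control should favour the pyranoside with axial methoxy group (anomeric effect), the β-L anomer, which crystallises; the ring ties up O1 and O5 and presents O3 and O4 as a cis-diol.

Step 2
Reactants: 2 methyl β-L-arabinopyranoside
Product: 4 methyl 3-O-methyl-β-L-arabinopyranoside, via stannylene acetal 3 (not isolated)
Conditions: Bu2SnO, MeOH, reflux, evaporate; MeI, CsF, DMF, 40 °C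
Reagents that add atoms: iodomethane, CI; dibutyltin oxide, CCCC[Sn](=O)CCCC (its tin stays only in 3)
Why: Regioselective alkylation through a dibutylstannylene acetal: the cis-3,4-diol forms the five-membered stannylene and its equatorial oxygen O3 is the activated nucleophile, fluoride raising its reactivity towards MeI. No stereocentre is touched.

Step 3
Reactants: 4 methyl 3-O-methyl-β-L-arabinopyranoside
Product: 5 3-O-methyl-L-arabinose diethyl dithioacetal
Conditions: EtSH, conc. HCl, 0 °C → rt
Reagents that add atoms: ethanethiol, CCS
Why: Acid mercaptolysis should cleave the glycoside and trap the aldose as the open-chain dithioacetal, which holds the sugar C1 (future C6) at the aldehyde level and frees O2, O4 and O5. The methyl ether is stable to these conditions.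

Step 4
Reactants: 5 3-O-methyl-L-arabinose diethyl dithioacetal
Product: 6 2,4,5-tris-O-(tert-butyldimethylsilyl)-3-O-methyl-L-arabinose diethyl dithioacetal
Conditions: TBSOTf, 2,6-lutidine, CH2Cl2, 0 °C → rt
Reagents that add atoms: tert-butyldimethylsilyl trifluoromethanesulfonate, CC(C)(C)[Si](C)(C)OS(=O)(=O)C(F)(F)F
Why: Exhaustive silylation with the silyl triflate should reach the hindered secondary hydroxyls next to the dithioacetal and the methyl ether; thioethers are inert to it.

Step 5
Reactants: 6 2,4,5-tris-O-(tert-butyldimethylsilyl)-3-O-methyl-L-arabinose diethyl dithioacetal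
Product: 7 2,4-bis-O-(tert-butyldimethylsilyl)-3-O-methyl-L-arabinose diethyl dithioacetal
Conditions: HF·pyridine, pyridine, THF, 0 °C
Reagents that add atoms: none
Why: Buffered fluoride cleaves the unhindered primary silyl ether well before the two secondary ones (steric discrimination in desilylation), which frees only the sugar C5 hydroxyl.

Step 6
Reactants: 7 2,4-bis-O-(tert-butyldimethylsilyl)-3-O-methyl-L-arabinose diethyl dithioacetal; 8 methyl (triphenylphosphoranylidene)acetate
Product: 10 methyl (2E,4S,5S,6R)-4,6-bis(tert-butyldimethylsilyloxy)-7,7-bis(ethylsulfanyl)-5-methoxyhept-2-enoate, via C5 aldehyde 9 (not isolated)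
Conditions: (COCl)2, DMSO, CH2Cl2, −78 °C; Et3N; then 8, −78 °C → rt
Reagents that add atoms: none
Why: Swern oxidation leaves dithioacetal and silyl ethers intact, and the epimerisable α-silyloxy aldehyde is trapped in the same flask by the stabilised ylide (Wittig reaction), which should give mainly the E enoate. No stereocentre is formed, and the alkene geometry does not matter for step 8.

Step 7
Reactants: 10 methyl (2E,4S,5S,6R)-4,6-bis(tert-butyldimethylsilyloxy)-7,7-bis(ethylsulfanyl)-5-methoxyhept-2-enoate
Product: 11 methyl (2E,4S,5S,6R)-4,6-bis(tert-butyldimethylsilyloxy)-5-methoxy-7-oxohept-2-enoate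
Conditions: I2, NaHCO3, acetone–H2O, 0 °C
Reagents that add atoms: water, O
Why: Iodine-mediated hydrolysis of the dithioacetal under bicarbonate buffer is mild enough for silyl ethers and the electron-poor alkene, and it avoids the base that would epimerise C5 or expel the C4 methoxide.

Step 8
Reactants: 11 methyl (2E,4S,5S,6R)-4,6-bis(tert-butyldimethylsilyloxy)-5-methoxy-7-oxohept-2-enoate
Product: 12 methyl (3S,4S,5S,6S)-3,5-bis(tert-butyldimethylsilyloxy)-6-hydroxy-4-methoxycyclohex-1-ene-1-carboxylate
Conditions: PMe3 (1.0 equiv), t-AmOH–THF (0.02 M), 0 °C → rt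
Reagents that add atoms: none
Why: PMe3 adds reversibly to C2 of the enoate to give a phosphonium ester enolate, whose α-carbon C1 adds to the C6 aldehyde; proton transfer from C1 and E1cB loss of PMe3 then restore C1=C2. The closest known reaction type is the phosphine-mediated intramolecular Morita–Baylis–Hillman cyclisation of enoate and enone aldehydes to five- and six-membered hydroxy enoates. The single ring closes in a 6-(enolexo)-exo-trig aldol mode, and the alkene geometry of 11 is immaterial because C2 is sp3 in the zwitterion. The only new stereocentre, C6, is set by the substrate: in the chair-like transition state C4–OMe and C5–OTBS sit equatorial and C3–OTBS axial, and the aldehyde oxygen takes the axial position, where it avoids allylic 1,3-strain with the exocyclic enolate and lies near the phosphonium centre on C2. That arrangement should deliver the C6 hydroxyl cis to the C5 silyloxy group (6S). The step needs ring closure to outrun intermolecular Rauhut–Currier and aldol pathways, which high dilution and the six-membered ring secure, and it needs C5 to keep its configuration, which the weakly basic, strongly nucleophilic phosphine and the absence of amine base secure. The tertiary alcohol cosolvent speeds the proton transfer that otherwise limits ester acceptors.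

Step 9
Reactants: 12 methyl (3S,4S,5S,6S)-3,5-bis(tert-butyldimethylsilyloxy)-6-hydroxy-4-methoxycyclohex-1-ene-1-carboxylate
Product: 13 methyl (3S,4S,5R,6S)-3,5,6-tris(tert-butyldimethylsilyloxy)-4-methoxycyclohex-1-ene-1-carboxylate
Conditions: TBSOTf, 2,6-lutidine, CH2Cl2, −40 → 0 °C
Reagents that add atoms: tert-butyldimethylsilyl trifluoromethanesulfonate, CC(C)(C)[Si](C)(C)OS(=O)(=O)C(F)(F)F
Why: Silylation of the hindered allylic carbinol with the silyl triflate protects O6 from hydride and amide base. Because O5 and O6 then carry the same group, any O5-to-O6 silyl shift during step 8 converges on the same compound.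

Step 10
Reactants: 13 methyl (3S,4S,5R,6S)-3,5,6-tris(tert-butyldimethylsilyloxy)-4-methoxycyclohex-1-ene-1-carboxylate
Product: 14 [(3S,4S,5R,6S)-3,5,6-tris(tert-butyldimethylsilyloxy)-4-methoxycyclohex-1-en-1-yl]methanol
Conditions: iBu2AlH, CH2Cl2, −78 °C; aq. potassium sodium tartrate
Reagents that add atoms: none
Why: 1,2-Reduction of the conjugated ester by the aluminium hydride should give the allylic alcohol without touching the alkene or the silyl ethers.

Step 11
Reactants: 14 [(3S,4S,5R,6S)-3,5,6-tris(tert-butyldimethylsilyloxy)-4-methoxycyclohex-1-en-1-yl]methanol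
Product: 15 (3S,4S,5R,6S)-3,5,6-tris(tert-butyldimethylsilyloxy)-4-methoxycyclohex-1-ene-1-carbaldehyde
Conditions: MnO2, CH2Cl2, rt
Reagents that add atoms: none
Why: Allylic oxidation with MnO2 is neutral and stops at the enal, which has no α-hydrogen to epimerise.

Step 12
Reactants: 15 (3S,4S,5R,6S)-3,5,6-tris(tert-butyldimethylsilyloxy)-4-methoxycyclohex-1-ene-1-carbaldehyde
Product: 16 (3S,4S,5R,6S)-1-ethynyl-3,5,6-tris(tert-butyldimethylsilyloxy)-4-methoxycyclohex-1-ene
Conditions: Me3SiCHN2, LiN(iPr)2, THF, −78 → 0 °C
Reagents that add atoms: trimethylsilyldiazomethane, C[Si](C)(C)C=[N+]=[N-]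
Why: Colvin rearrangement: the lithiated silyldiazomethane adds to the aldehyde, Peterson elimination gives a diazoalkene, and loss of N2 with 1,2-hydride shift of the alkylidene carbene gives the terminal alkyne C7≡C8. The aprotic conditions avoid the conjugate addition of methanol that spoils diazophosphonate homologation of enals.

Step 13
Reactants: 17 trimethyl[(2-methylbut-3-yn-2-yl)oxy]silane; 18 2,3-dibromopropene
Product: 21 (E)-6-bromo-2-methylhepta-3,6-dien-2-ol, via alkenylzirconocene chloride 19 (not isolated), via trimethylsilyl ether 20 (not isolated)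
Conditions: Cp2Zr(H)Cl, THF, rt; 18, CuCl (10 mol %), rt; then K2CO3 (cat.), MeOH, rt
Reagents that add atoms: chloridobis(cyclopentadienyl)hydridozirconium, [H][Zr](Cl)(C1C=CC=C1)C1C=CC=C1 (its zirconium stays only in 19)
Why: Syn-hydrozirconation places the metal on the terminal carbon and fixes the E C11=C12 alkene. CuCl-catalysed allylation of the alkenylzirconocene attacks the allylic C–Br bond only (direct and allylic displacement give the same product) and forms C10–C11; methanolysis then removes the labile silyl group.

Step 14
Reactants: 16 (3S,4S,5R,6S)-1-ethynyl-3,5,6-tris(tert-butyldimethylsilyloxy)-4-methoxycyclohex-1-ene; 21 (E)-6-bromo-2-methylhepta-3,6-dien-2-ol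
Product: 22 (3E)-2-methyl-6-methylidene-8-[(3S,4S,5R,6S)-3,5,6-tris(tert-butyldimethylsilyloxy)-4-methoxycyclohex-1-en-1-yl]oct-3-en-7-yn-2-ol
Conditions: Pd(PPh3)4 (5 mol %), CuI (10 mol %), iPr2NH, THF (degassed), rt
Reagents that add atoms: none
Why: Sonogashira coupling: oxidative addition of the vinylic C9–Br bond to zerovalent palladium and transfer of the copper acetylide form C8–C9. The free tertiary alcohol is tolerated, and no allylic ester is present yet for the catalyst to ionise.

Step 15
Reactants: 22 (3E)-2-methyl-6-methylidene-8-[(3S,4S,5R,6S)-3,5,6-tris(tert-butyldimethylsilyloxy)-4-methoxycyclohex-1-en-1-yl]oct-3-en-7-yn-2-ol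
Product: 23 (3S,4S,5S,6S)-1-[(5E)-7-hydroxy-7-methyl-3-methylideneoct-5-en-1-yn-1-yl]-4-methoxycyclohex-1-ene-3,5,6-triol
Conditions: Bu4NF, THF, 0 °C → rt
Reagents that add atoms: none
Why: Fluoride cleaves all three silyl ethers without acid, so the tertiary allylic alcohol, the enyne and the skipped diene should survive.

Step 16
Reactants: 23 (3S,4S,5S,6S)-1-[(5E)-7-hydroxy-7-methyl-3-methylideneoct-5-en-1-yn-1-yl]-4-methoxycyclohex-1-ene-3,5,6-triol
Product: 26 (1S,4S,5S,6R)-4,5-dihydroxy-3-[(5E)-7-hydroxy-7-methyl-3-methylideneoct-5-en-1-yn-1-yl]-6-methoxycyclohex-2-en-1-yl acetate (the target), via 5,6-O-phenylboronate 24 (not isolated), via boronate 3-acetate 25 (not isolated)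
Conditions: PhB(OH)2 (1.05 equiv), pyridine, 4 Å MS, rt; Ac2O, 0 °C → rt; then pinacol, MeOH, rt
Reagents that add atoms: acetic anhydride, CC(=O)OC(C)=O; phenylboronic acid, OB(O)c1ccccc1 (its boron and phenyl stay only in 24 and 25)
Why: Transient boronate protection: the cis-5,6-diol alone can form the five-membered cyclic boronate, which leaves the C3 hydroxyl as the only acylable secondary alcohol (the tertiary C13 hydroxyl does not react with Ac2O in pyridine). Neutral transesterification with pinacol then frees the diol without acid or base, so the acetate and the tertiary allylic alcohol are not exposed to either.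

## Compound list

1 | L-arabinose, (2R,3S,4S)-2,3,4,5-tetrahydroxypentanal (aldehydo form) | O=C[C@H](O)[C@@H](O)[C@@H](O)CO | starting material
2 | methyl β-L-arabinopyranoside | CO[C@@H]1[C@H](O)[C@@H](O)[C@@H](O)CO1 | intermediate
3 | methyl 3,4-O-(dibutylstannanediyl)-β-L-arabinopyranoside | CO[C@@H]1[C@H](O)[C@H]2O[Sn](CCCC)(CCCC)O[C@H]2CO1 | intermediate (not isolated)
4 | methyl 3-O-methyl-β-L-arabinopyranoside | CO[C@@H]1[C@H](O)[C@@H](OC)[C@@H](O)CO1 | intermediate
5 | 3-O-methyl-L-arabinose diethyl dithioacetal | CCSC(SCC)[C@H](O)[C@@H](OC)[C@@H](O)CO | intermediate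
6 | 2,4,5-tris-O-(tert-butyldimethylsilyl)-3-O-methyl-L-arabinose diethyl dithioacetal | CCSC(SCC)[C@H](O[Si](C)(C)C(C)(C)C)[C@@H](OC)[C@@H](O[Si](C)(C)C(C)(C)C)CO[Si](C)(C)C(C)(C)C | intermediate
7 | 2,4-bis-O-(tert-butyldimethylsilyl)-3-O-methyl-L-arabinose diethyl dithioacetal | CCSC(SCC)[C@H](O[Si](C)(C)C(C)(C)C)[C@@H](OC)[C@@H](O[Si](C)(C)C(C)(C)C)CO | intermediate
8 | methyl (triphenylphosphoranylidene)acetate | COC(=O)C=P(c1ccccc1)(c1ccccc1)c1ccccc1 | starting material
9 | 2,4-bis-O-(tert-butyldimethylsilyl)-3-O-methyl-L-arabino-pentodialdose 1-(diethyl dithioacetal) | CCSC(SCC)[C@H](O[Si](C)(C)C(C)(C)C)[C@@H](OC)[C@@H](O[Si](C)(C)C(C)(C)C)C=O | intermediate (not isolated)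
10 | methyl (2E,4S,5S,6R)-4,6-bis(tert-butyldimethylsilyloxy)-7,7-bis(ethylsulfanyl)-5-methoxyhept-2-enoate | CCSC(SCC)[C@H](O[Si](C)(C)C(C)(C)C)[C@@H](OC)[C@@H](O[Si](C)(C)C(C)(C)C)/C=C/C(=O)OC | intermediate
11 | methyl (2E,4S,5S,6R)-4,6-bis(tert-butyldimethylsilyloxy)-5-methoxy-7-oxohept-2-enoate | COC(=O)/C=C/[C@H](O[Si](C)(C)C(C)(C)C)[C@H](OC)[C@@H](O[Si](C)(C)C(C)(C)C)C=O | intermediate
12 | methyl (3S,4S,5S,6S)-3,5-bis(tert-butyldimethylsilyloxy)-6-hydroxy-4-methoxycyclohex-1-ene-1-carboxylate | COC(=O)C1=C[C@H](O[Si](C)(C)C(C)(C)C)[C@H](OC)[C@@H](O[Si](C)(C)C(C)(C)C)[C@H]1O | intermediate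
13 | methyl (3S,4S,5R,6S)-3,5,6-tris(tert-butyldimethylsilyloxy)-4-methoxycyclohex-1-ene-1-carboxylate | COC(=O)C1=C[C@H](O[Si](C)(C)C(C)(C)C)[C@H](OC)[C@@H](O[Si](C)(C)C(C)(C)C)[C@H]1O[Si](C)(C)C(C)(C)C | intermediate
14 | [(3S,4S,5R,6S)-3,5,6-tris(tert-butyldimethylsilyloxy)-4-methoxycyclohex-1-en-1-yl]methanol | OCC1=C[C@H](O[Si](C)(C)C(C)(C)C)[C@H](OC)[C@@H](O[Si](C)(C)C(C)(C)C)[C@H]1O[Si](C)(C)C(C)(C)C | intermediate
15 | (3S,4S,5R,6S)-3,5,6-tris(tert-butyldimethylsilyloxy)-4-methoxycyclohex-1-ene-1-carbaldehyde | O=CC1=C[C@H](O[Si](C)(C)C(C)(C)C)[C@H](OC)[C@@H](O[Si](C)(C)C(C)(C)C)[C@H]1O[Si](C)(C)C(C)(C)C | intermediate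
16 | (3S,4S,5R,6S)-1-ethynyl-3,5,6-tris(tert-butyldimethylsilyloxy)-4-methoxycyclohex-1-ene | C#CC1=C[C@H](O[Si](C)(C)C(C)(C)C)[C@H](OC)[C@@H](O[Si](C)(C)C(C)(C)C)[C@H]1O[Si](C)(C)C(C)(C)C | intermediate
17 | trimethyl[(2-methylbut-3-yn-2-yl)oxy]silane | C#CC(C)(C)O[Si](C)(C)C | starting material
18 | 2,3-dibromopropene | C=C(Br)CBr | starting material
19 | chloridobis(cyclopentadienyl)[(1E)-3-methyl-3-(trimethylsilyloxy)but-1-en-1-yl]zirconium | C[Si](C)(C)OC(C)(C)/C=C/[Zr](Cl)(C1C=CC=C1)C1C=CC=C1 | intermediate (not isolated)
20 | {[(3E)-6-bromo-2-methylhepta-3,6-dien-2-yl]oxy}trimethylsilane | C=C(Br)C/C=C/C(C)(C)O[Si](C)(C)C | intermediate (not isolated)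
21 | (E)-6-bromo-2-methylhepta-3,6-dien-2-ol | C=C(Br)C/C=C/C(C)(C)O | intermediate
22 | (3E)-2-methyl-6-methylidene-8-[(3S,4S,5R,6S)-3,5,6-tris(tert-butyldimethylsilyloxy)-4-methoxycyclohex-1-en-1-yl]oct-3-en-7-yn-2-ol | C=C(C#CC1=C[C@H](O[Si](C)(C)C(C)(C)C)[C@H](OC)[C@@H](O[Si](C)(C)C(C)(C)C)[C@H]1O[Si](C)(C)C(C)(C)C)C/C=C/C(C)(C)O | intermediate
23 | (3S,4S,5S,6S)-1-[(5E)-7-hydroxy-7-methyl-3-methylideneoct-5-en-1-yn-1-yl]-4-methoxycyclohex-1-ene-3,5,6-triol | C=C(C#CC1=C[C@H](O)[C@H](OC)[C@@H](O)[C@H]1O)C/C=C/C(C)(C)O | intermediate
24 | 5,6-O-(phenylboranediyl) derivative of 23 (cis-fused 2-phenyl-1,3,2-dioxaborolane on O5 and O6; 3S,4S,5S,6S) | C=C(C#CC1=C[C@H](O)[C@H](OC)[C@H]2OB(c3ccccc3)O[C@@H]12)C/C=C/C(C)(C)O | intermediate (not isolated)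
25 | 3-O-acetyl-5,6-O-(phenylboranediyl) derivative of 23 (3S,4R,5S,6S) | C=C(C#CC1=C[C@H](OC(C)=O)[C@H](OC)[C@H]2OB(c3ccccc3)O[C@@H]12)C/C=C/C(C)(C)O | intermediate (not isolated)
26 | (1S,4S,5S,6R)-4,5-dihydroxy-3-[(5E)-7-hydroxy-7-methyl-3-methylideneoct-5-en-1-yn-1-yl]-6-methoxycyclohex-2-en-1-yl acetate (3S,4R,5S,6S in target numbering) | C=C(C#CC1=C[C@H](OC(C)=O)[C@H](OC)[C@@H](O)[C@H]1O)C/C=C/C(C)(C)O | target

## Step count and least certain steps

Total step count: 16. Longest linear sequence: 15 steps (steps 1 to 12 and 14 to 16, from 1); step 13 is the one-step side branch.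

Step 8 (key step). The most likely failure is stalling of the conjugate addition. The phosphine must attack a β-carbon flanked by the C3 silyloxy group, and an oxo-ester is only a modest acceptor, so oligomerisation of the aldehyde or intermolecular coupling could take over before the ring closes. Correction of C6 afterwards by an oxidation and hydride reduction cycle is not relied on, because a small hydride would be expected to attack axially and return the 5,6-trans isomer. The fallback sets out from 11 and separates the trigger from the elimination. Me2AlSPh in CH2Cl2 at −78 °C adds thiolate to C2, and the aluminium enolate closes onto the C6 aldehyde through the same chair. This gives methyl 3,5-bis(tert-butyldimethylsilyloxy)-6-hydroxy-4-methoxy-2-(phenylsulfanyl)cyclohexane-1-carboxylate F1 as a mixture at C1 and C2. Oxidation with mCPBA at −78 °C gives the sulfoxide F2. Warming, or Et3N if the acidic C1 hydrogen has to be removed in an E1cB sense, expels the sulfenate towards C1 and away from the oxygen-bearing C3. The sequence returns to the route at 12.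

Step 2. Regiocontrol may be incomplete, with some methylation at O2 or O4 or double methylation, because iodomethane is a sluggish partner for stannylene acetals and forcing conditions erode selectivity. The fallback sets out from 1 and uses the furanose form, in which O3 is the only free hydroxyl.
- Silylation of the primary hydroxyl with tert-butyldiphenylsilyl chloride in pyridine gives 5-O-(tert-butyldiphenylsilyl)-L-arabinofuranose F3.
- Acetone, 2,2-dimethoxypropane and TsOH give 5-O-(tert-butyldiphenylsilyl)-1,2-O-isopropylidene-β-L-arabinofuranose F4.
- NaH and MeI in THF give its 3-O-methyl ether F5.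
- Bu4NF gives 1,2-O-isopropylidene-3-O-methyl-β-L-arabinofuranose F6.
- EtSH and conc. HCl cleave the acetonide and open the furanose; the sequence returns to the route at 5.

Step 12. The lithiated diazo reagent may add without the rearrangement going to completion, or may act as a base on the crowded, silyl-rich enal, so conversion to the alkyne may be poor. The fallback sets out from 15 and uses the Corey–Fuchs sequence. CBr4, PPh3 and Et3N in CH2Cl2 at 0 °C give the dibromodiene (3S,4S,5R,6S)-1-(2,2-dibromoethenyl)-3,5,6-tris(tert-butyldimethylsilyloxy)-4-methoxycyclohex-1-ene F7. n-BuLi (2.2 equiv) in THF at −78 °C, by bromine–lithium exchange and 1,2-shift followed by protonation, returns to the route at 16.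

Step 16. Regiocontrol may be lost if the boronate exchanges or opens during acylation, which would allow acetyl transfer to O5 or O6, or release of the diol may be incomplete. The fallback sets out from 23 and isolates the masked diol. 2,2-Dimethoxypropane and pyridinium p-toluenesulfonate in acetone give the 5,6-O-isopropylidene derivative F8. Ac2O in pyridine gives its 3-acetate F9. Aqueous acetic acid at rt removes the acetonide and returns to the route at 26. The acid exposure of the tertiary allylic alcohol is the price of this variant.

## Further compounds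

F1 | step 8 | methyl 3,5-bis(tert-butyldimethylsilyloxy)-6-hydroxy-4-methoxy-2-(phenylsulfanyl)cyclohexane-1-carboxylate (C3 to C6 as in 12, mixture at C1 and C2) | COC(=O)C1C(Sc2ccccc2)[C@H](O[Si](C)(C)C(C)(C)C)[C@H](OC)[C@@H](O[Si](C)(C)C(C)(C)C)[C@H]1O
F2 | step 8 | methyl 3,5-bis(tert-butyldimethylsilyloxy)-6-hydroxy-4-methoxy-2-(phenylsulfinyl)cyclohexane-1-carboxylate (C3 to C6 as in 12, mixture at C1, C2 and sulfur) | COC(=O)C1C(S(=O)c2ccccc2)[C@H](O[Si](C)(C)C(C)(C)C)[C@H](OC)[C@@H](O[Si](C)(C)C(C)(C)C)[C@H]1O
F3 | step 2 | 5-O-(tert-butyldiphenylsilyl)-L-arabinofuranose (anomeric mixture) | OC1O[C@@H](CO[Si](c2ccccc2)(c2ccccc2)C(C)(C)C)[C@H](O)[C@H]1O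
F4 | step 2 | 5-O-(tert-butyldiphenylsilyl)-1,2-O-isopropylidene-β-L-arabinofuranose | CC1(C)O[C@H]2O[C@@H](CO[Si](c3ccccc3)(c3ccccc3)C(C)(C)C)[C@H](O)[C@H]2O1
F5 | step 2 | 5-O-(tert-butyldiphenylsilyl)-1,2-O-isopropylidene-3-O-methyl-β-L-arabinofuranose | CC1(C)O[C@H]2O[C@@H](CO[Si](c3ccccc3)(c3ccccc3)C(C)(C)C)[C@H](OC)[C@H]2O1
F6 | step 2 | 1,2-O-isopropylidene-3-O-methyl-β-L-arabinofuranose | CC1(C)O[C@H]2O[C@@H](CO)[C@H](OC)[C@H]2O1
F7 | step 12 | (3S,4S,5R,6S)-1-(2,2-dibromoethenyl)-3,5,6-tris(tert-butyldimethylsilyloxy)-4-methoxycyclohex-1-ene | BrC(Br)=CC1=C[C@H](O[Si](C)(C)C(C)(C)C)[C@H](OC)[C@@H](O[Si](C)(C)C(C)(C)C)[C@H]1O[Si](C)(C)C(C)(C)C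
F8 | step 16 | 5,6-O-isopropylidene derivative of 23 (cis-fused acetonide on O5 and O6) | C=C(C#CC1=C[C@H](O)[C@H](OC)[C@H]2OC(C)(C)O[C@@H]12)C/C=C/C(C)(C)O
F9 | step 16 | 3-O-acetyl-5,6-O-isopropylidene derivative of 23 | C=C(C#CC1=C[C@H](OC(C)=O)[C@H](OC)[C@H]2OC(C)(C)O[C@@H]12)C/C=C/C(C)(C)O
A1 | alternative 1 | 4,4-dimethoxycyclohexa-2,5-dien-1-one | COC1(OC)C=CC(=O)C=C1
A2 | alternative 1 | 5,6-epoxy-4,4-dimethoxycyclohex-2-en-1-one (oxirane across target C4 and C5, single enantiomer) | O=C1C=CC(OC)(OC)[C@H]2O[C@@H]12
A3 | alternative 2 | D-galactose (aldehydo form) | O=C[C@H](O)[C@@H](O)[C@@H](O)[C@H](O)CO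
A4 | alternative 2 | methyl 6-deoxy-3,4-O-isopropylidene-2-O-methyl-β-L-arabino-hex-5-enopyranoside | C=C1O[C@H](OC)[C@H](OC)[C@H]2OC(C)(C)O[C@@H]12
A5 | alternative 2 | 3-hydroxy-4-methoxy-5,6-O-isopropylidenecyclohexan-1-one (target numbering) | O=C1C[C@H](O)[C@H](OC)[C@H]2OC(C)(C)O[C@@H]12
A6 | alternative 3 | (Z)-enynal dialdehyde: 4,5-cis-5-formyl-2,2-dimethyl-1,3-dioxolan-4-yl group on C1, triisopropylsilylethynyl on C1, formyl on C2 of the alkene | O=C/C=C(C#C[Si](C(C)C)(C(C)C)C(C)C)\[C@@H]1OC(C)(C)O[C@@H]1C=O
A7 | alternative 3 | 1-(triisopropylsilylethynyl)cyclohexene-3,4-diol with C5/C6 acetonide (target numbering) | CC(C)[Si](C(C)C)(C(C)C)C#CC1=C[C@H](O)[C@H](O)[C@H]2OC(C)(C)O[C@@H]12
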